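Cuts: the oxirane oxygen on C1–C10, the C8 angelate and the C13 methylene are removed first. Ring A (the ten-membered carbocycle) is then opened between C3, a secondary carbinol, and C4, the tertiary carbinol that carries C15H2OH. These two adjacent ring carbons form a vicinal diol, which is exactly what a reductive aldehyde–ketone union delivers.
The open chain is cut further at C5–C6 (aldol), C7–C11 (epoxide opening) and C7=C8 (Wittig), back to the C3–C8 unit hidden in 4-methylanisole.
Forward: Birch reduction and enol-ether ozonolysis give C3–C8 with the Z C1–C10 alkene. C6–C7, C11–C12 and C5–C4–C15 are added in that order. Ring B (γ-lactone) closes first, ring A second (SmI2), ring C (oxirane) last.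
Stereochemistry: C8 and C7 come from a Sharpless epoxidation and its SN2 opening, C6 from a Felkin–Anh/1,3-anti Mukaiyama aldol, and C3 and C4 from the samarium-bridged coupling. C1 and C10 come from 3-OH-directed epoxidation of the Z alkene, and the Z ester enters as angelic acid.

Key step: step 17

Remark: germacrane numbering (ring C1–C10, C11–C13 on the lactone side, C14 the methyl on C10, C15 on C4) is used for every intermediate, and α/β refer to the usual drawing with H-7 α.

Step 1
Reactants: 1 4-methylanisole
Product: 2 1-methoxy-4-methylcyclohexa-1,4-diene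
Conditions: Li, NH3 (l), t-BuOH, THF, −78 to −33 °C; then NH4Cl
Reagents that add atoms: none
Why: Birch reduction leaves both donor substituents on sp2 carbons, so the 1,4-diene with one enol-ether and one trisubstituted double bond should form, and the ring fixes the later C1–C10 alkene as Z.

Step 2
Reactants: 2 1-methoxy-4-methylcyclohexa-1,4-diene
Product: 4 methyl (Z)-4-methyl-6-oxohex-3-enoate (C3 ester/C8 aldehyde), via methoxy hydroperoxide 3 (not isolated)
Conditions: O3 (1 equiv), CH2Cl2/MeOH, −78 °C; then Me2S, −78 °C to rt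
Reagents that add atoms: ozone [O-][O+]=O
Why: Chemoselective ozonolysis should cleave only the far more electron-rich enol-ether double bond, the carbonyl oxide being trapped by methanol as 3 and reduced by Me2S, so that the ring-derived Z alkene survives between ester and aldehyde.

Step 3
Reactants: 4 methyl (Z)-4-methyl-6-oxohex-3-enoate; 5 methyl (triphenylphosphoranylidene)acetate
Product: 6 dimethyl (2E,5Z)-5-methylocta-2,5-dienedioate
Conditions: CH2Cl2, 0 °C to rt
Reagents that add atoms: none
Why: Wittig olefination with a stabilised, almost non-basic ylide should give the E C7=C8 enoate without drawing the β,γ-double bond into conjugation.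

Step 4
Reactants: 6 dimethyl (2E,5Z)-5-methylocta-2,5-dienedioate
Product: 7 (2E,5Z)-5-methylocta-2,5-diene-1,8-diol
Conditions: iBu2AlH (4.5 equiv), CH2Cl2, −78 to 0 °C; aq potassium sodium tartrate
Reagents that add atoms: none
Why: Ester reduction with iBu2AlH is a clean 1,2-reduction even on the enoate, so the allylic C6 alcohol and the homoallylic C3 alcohol should result with both alkene geometries intact.

Step 5
Reactants: 7 (2E,5Z)-5-methylocta-2,5-diene-1,8-diol
Product: 8 (Z)-5-[(2R,3R)-3-(hydroxymethyl)oxiran-2-yl]-4-methylpent-3-en-1-ol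
Conditions: Ti(OiPr)4 (10 mol %), D-(−)-diisopropyl tartrate (12 mol %), t-BuOOH, 4 Å MS, CH2Cl2, −20 °C
Reagents that add atoms: tert-butyl hydroperoxide CC(C)(C)OO
Why: In the Sharpless asymmetric epoxidation only the allylic-alcohol alkene is activated on titanium (the homoallylic C1–C10 alkene reacts far more slowly), and the D-(−)-tartrate delivers oxygen to the face that sets C8 as R together with the transient R centre at C7.

Step 6
Reactants: 8 (Z)-5-[(2R,3R)-3-(hydroxymethyl)oxiran-2-yl]-4-methylpent-3-en-1-ol; 9 vinylmagnesium bromide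
Product: 10 (2S,3R,5Z)-2-ethenyl-5-methyloct-5-ene-1,3,8-triol (7S,8R)
Conditions: 9 (5 equiv), CuI (20 mol %), THF/Et2O, −40 to −10 °C
Reagents that add atoms: none
Why: Copper-catalysed Grignard opening of a 2,3-epoxy alcohol takes place at C7 (the carbon next to the carbinol, favoured by the alkoxide and by the β-branched chain on C8) with SN2 inversion, so the trans-epoxide should give the anti C7-vinyl/C8-hydroxy pair with C8 untouched.

Step 7
Reactants: 10 (2S,3R,5Z)-2-ethenyl-5-methyloct-5-ene-1,3,8-triol
Product: 11 (Z)-5-[(2S,4R,5S)-5-ethenyl-2-(4-methoxyphenyl)-1,3-dioxan-4-yl]-4-methylpent-3-en-1-ol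
Conditions: 4-MeOC6H4CH(OMe)2, PPTS (cat.), CH2Cl2, rt
Reagents that add atoms: 4-methoxybenzaldehyde dimethyl acetal COc1ccc(cc1)C(OC)OC
Why: Acid-catalysed transacetalisation under thermodynamic control can form a six-membered acetal only across the O6/O8 1,3-diol, with aryl group, C9 chain and vinyl group all equatorial (acetal carbon S), and it leaves the C3 hydroxyl free.

Step 8
Reactants: 11 (Z)-5-[(2S,4R,5S)-5-ethenyl-2-(4-methoxyphenyl)-1,3-dioxan-4-yl]-4-methylpent-3-en-1-ol
Product: 13 (Z)-5-[(2S,4R,5S)-5-(2-hydroxyethyl)-2-(4-methoxyphenyl)-1,3-dioxan-4-yl]-4-methylpent-3-en-1-ol, via bis-boryl adduct 12 (not isolated)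
Conditions: 9-BBN (2.5 equiv), THF, 0 °C to rt; then NaOH, H2O2, 0 °C
Reagents that add atoms: hydrogen peroxide OO
Why: In this hydroboration–oxidation the bulky dialkylborane adds anti-Markovnikov to the monosubstituted vinyl group much faster than to the trisubstituted C1–C10 alkene, the free hydroxyl only consuming one equivalent as a borinate, so C12 should emerge as a primary alcohol.

Step 9
Reactants: 13 (Z)-5-[(2S,4R,5S)-5-(2-hydroxyethyl)-2-(4-methoxyphenyl)-1,3-dioxan-4-yl]-4-methylpent-3-en-1-ol
Product: 14 (2S,4R,5S)-4-[(Z)-5-(tert-butyldimethylsilyloxy)-2-methylpent-2-enyl]-5-[2-(tert-butyldimethylsilyloxy)ethyl]-2-(4-methoxyphenyl)-1,3-dioxane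
Conditions: TBSCl (2.5 equiv), imidazole, DMF, rt
Reagents that add atoms: tert-butyldimethylsilyl chloride CC(C)(C)[Si](C)(C)Cl
Why: Imidazole-promoted silylation of two unhindered primary alcohols is routine and gives O3 and O12 the same label for later joint release.

Step 10
Reactants: 14 the bis-TBS acetal
Product: 15 (2S,3R,5Z)-8-(tert-butyldimethylsilyloxy)-2-[2-(tert-butyldimethylsilyloxy)ethyl]-3-(4-methoxybenzyloxy)-5-methyloct-5-en-1-ol
Conditions: iBu2AlH (3 equiv), CH2Cl2, −78 to 0 °C
Reagents that add atoms: none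
Why: In the regioselective reductive opening of a 4-methoxybenzylidene acetal aluminium binds the less hindered O6, so hydride delivery should leave the PMB group on the secondary O8 and free the primary C6 alcohol.

Step 11
Reactants: 15 the C6 primary alcohol
Product: 16 (2R,3R,5Z)-8-(tert-butyldimethylsilyloxy)-2-[2-(tert-butyldimethylsilyloxy)ethyl]-3-(4-methoxybenzyloxy)-5-methyloct-5-enal (C6 aldehyde)
Conditions: Dess–Martin periodinane, CH2Cl2, 0 °C to rt
Reagents that add atoms: none
Why: Dess–Martin oxidation is fast and close to neutral, so the α-stereocentre C7 should not epimerise (the descriptor changes only through priorities).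

Step 12
Reactants: 17 hydroxyacetone
Product: 18 1-(tert-butyldiphenylsilyloxy)propan-2-one
Conditions: TBDPSCl, imidazole, CH2Cl2, rt
Reagents that add atoms: tert-butyldiphenylsilyl chloride CC(C)(C)[Si](Cl)(c1ccccc1)c1ccccc1
Why: Standard silylation of a primary alcohol installs on O15 a group that outlasts the TBS ethers and is a poor leaving group next to the later ketone.

Step 13
Reactants: 18 1-(tert-butyldiphenylsilyloxy)propan-2-one
Product: 19 tert-butyldiphenyl{[2-(trimethylsilyloxy)prop-2-en-1-yl]oxy}silane
Conditions: LiN(iPr)2, TMSCl (present from the start), THF, −78 °C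
Reagents that add atoms: chlorotrimethylsilane C[Si](C)(C)Cl
Why: Kinetic silyl enol ether formation with an irreversible hindered base and internal quench should remove a proton of the open methyl group rather than of the CH2 shielded by the OTBDPS group.

Step 14
Reactants: 16 the C6 aldehyde; 19 the enol silane
Product: 20 (4R,5S,6R,8Z)-11-(tert-butyldimethylsilyloxy)-5-[2-(tert-butyldimethylsilyloxy)ethyl]-1-(tert-butyldiphenylsilyloxy)-4-hydroxy-6-(4-methoxybenzyloxy)-8-methylundec-8-en-2-one (6R,7S,8R in germacrane numbering)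
Conditions: 19 (2.5 equiv) premixed with 16, BF3·OEt2 (1.1 equiv) added last, CH2Cl2, −78 °C
Reagents that add atoms: none
Why: In this Mukaiyama aldol with a non-chelating Lewis acid the Felkin–Anh preference of C7 and the polar 1,3-anti induction of the 8-OPMB group reinforce each other for the anti-configured aldehyde, so the open transition state should set C6 as R, syn to the C11 branch and anti to O8.

Step 15
Reactants: 20 the aldol adduct
Product: 21 (4R,5S,6R,8Z)-1-(tert-butyldiphenylsilyloxy)-4,11-dihydroxy-5-(2-hydroxyethyl)-6-(4-methoxybenzyloxy)-8-methylundec-8-en-2-one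
Conditions: HF·pyridine, pyridine, THF, 0 °C
Reagents that add atoms: none
Why: Buffered fluoride desilylation cleaves primary TBS ethers much faster than the primary TBDPS ether and should leave the β-hydroxy ketone and the PMB ether alone.

Step 16
Reactants: 21 the triol ketone
Product: 23 (3Z,6R)-6-(4-methoxybenzyloxy)-4-methyl-6-{(2R,3R)-5-oxo-2-[3-(tert-butyldiphenylsilyloxy)-2-oxopropyl]oxolan-3-yl}hex-3-enal (open-chain keto-aldehyde with trans lactone), via lactol aldehyde 22 (not isolated)
Conditions: TEMPO (20 mol %), PhI(OAc)2 (3.5 equiv), CH2Cl2, rt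
Reagents that add atoms: none
Why: Oxoammonium oxidation is selective for primary alcohols, so C3 should stop at the aldehyde while the C12 aldehyde is captured by the 6-OH as lactol 22 and oxidised on to ring B (oxidative lactonisation of a 1,4-diol), whose trans C6/C7 relationship follows from the centres already in place.

Step 17
Reactants: 23 the keto-aldehyde
Product: 24 (1(10)Z)-3β,4α-dihydroxy-8β-(4-methoxybenzyloxy)-15-(tert-butyldiphenylsilyloxy)germacr-1(10)-en-12,6α-olide (6βH/7αH; saturated lactone)
Conditions: SmI2 (4 equiv, 0.1 M in THF), 23 added by syringe pump to a final 2 mM, THF, −40 °C to rt; aq NaHCO3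
Reagents that add atoms: none
Why: One electron from SmI2 goes to the C3 aldehyde, the more reducible of the two carbonyl groups, and the ketyl so formed stays on trivalent samarium, which also binds the C4 ketone oxygen; C3 then attacks C4, a second electron is taken up and the cyclic samarium diolate is protonated on work-up. The closest known reaction type is the SmI2-mediated intramolecular pinacol coupling of keto-aldehydes, which has been used for medium and large carbocyclic 1,2-diols. Ring A closes in a 10-exo-trig mode (C3 radical onto the C4 carbonyl carbon, oxygen outside the ring), and the Z alkene and the trans-fused lactone remove several rotors so that the two termini lie close. C3 is set by the metal bridge: O3 and O4 must stay gauche on samarium while the ring bonds C2–C3 and C4–C5 prefer an anti arrangement, and this combination corresponds to 3β-OH/4α-OH, that is O3 on the same side as C15. C4 is set by C6: in the folded chain the large CH2OTBDPS arm turns outward, away from the lactone, so that C3 reaches the ketone face that leaves O4 α. The step needs reduction of the aldehyde before the ketone, retention of the α-silyloxy and β-acyloxy groups and ring closure rather than dimerisation, which the poor leaving-group quality of silyloxide, the absence of HMPA and of proton donors, the low temperature and slow addition into excess reagent should secure.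

Step 18
Reactants: 24 the ten-membered diol
Product: 25 (1(10)Z)-3β,4α-bis(triethylsilyloxy)-8β-(4-methoxybenzyloxy)-15-(tert-butyldiphenylsilyloxy)germacr-1(10)-en-12,6α-olide
Conditions: TESOTf (3 equiv), 2,6-lutidine, CH2Cl2, −78 to 0 °C
Reagents that add atoms: triethylsilyl trifluoromethanesulfonate CC[Si](CC)(CC)OS(=O)(=O)C(F)(F)F
Why: Silyl triflate/lutidine silylation is strong enough for the tertiary C4 hydroxyl as well as the secondary C3 hydroxyl and removes both acidic protons before enolate chemistry.

Step 19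
Reactants: 25 the bis-TES ether
Product: 28 (1(10)Z)-3β,4α-bis(triethylsilyloxy)-8β-(4-methoxybenzyloxy)-15-(tert-butyldiphenylsilyloxy)germacra-1(10),11(13)-dien-12,6α-olide, via Mannich base 26 (not isolated), via methiodide 27 (not isolated)
Conditions: LiN(iPr)2, THF, −78 °C; Me2N=CH2 iodide, −78 °C to rt; MeI, THF, rt; aq NaHCO3, CH2Cl2
Reagents that add atoms: Eschenmoser's salt (N,N-dimethylmethyleneiminium iodide) C[N+](C)=C.[I-]
Why: Lactone α-methylenation by Mannich reaction with Eschenmoser's salt, N-methylation and Hofmann-type elimination should work because C11 is the only enolisable position and its transient stereocentre disappears in the alkene.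

Step 20
Reactants: 28 the α-methylene lactone
Product: 29 (1(10)Z)-8β-hydroxy-3β,4α-bis(triethylsilyloxy)-15-(tert-butyldiphenylsilyloxy)germacra-1(10),11(13)-dien-12,6α-olide
Conditions: DDQ, CH2Cl2/pH 7 buffer, 0 °C
Reagents that add atoms: none
Why: Oxidative PMB cleavage with DDQ attacks only the electron-rich benzyl ether and should spare the silyl ethers, the isolated alkene and the electron-poor methylene lactone.

Step 21
Reactants: 29 the C8 alcohol; 30 angelic acid
Product: 31 (1(10)Z)-8β-angeloyloxy-3β,4α-bis(triethylsilyloxy)-15-(tert-butyldiphenylsilyloxy)germacra-1(10),11(13)-dien-12,6α-olide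
Conditions: 30, 2,4,6-Cl3C6H2COCl, Et3N, toluene, rt; then 29, 80 °C
Reagents that add atoms: none
Why: In this Yamaguchi-type mixed-anhydride esterification the hindered aroyl carbonyl steers the 8β-hydroxyl to the angeloyl carbonyl, the omission of a nucleophilic catalyst suppresses Z-to-E isomerisation, and C8 keeps its configuration because only the O–H bond reacts.

Step 22
Reactants: 31 the silylated angelate
Product: 32 (1(10)Z)-8β-angeloyloxy-3β,4α,15-trihydroxygermacra-1(10),11(13)-dien-12,6α-olide
Conditions: HF·pyridine, THF, 0 °C to rt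
Reagents that add atoms: none
Why: Global fluoride desilylation under mildly acidic conditions is tolerated by angelate, methylene lactone and alkene, and no epoxide is present yet that could be opened.

Step 23
Reactants: 32 the triol
Product: 33 CNP0307250.1: 8β-angeloyloxy-1β,10β-epoxy-3β,4α,15-trihydroxygermacr-11(13)-en-12,6α-olide
Conditions: VO(acac)2 (5 mol %), t-BuOOH, CH2Cl2, 0 °C
Reagents that add atoms: tert-butyl hydroperoxide CC(C)(C)OO
Why: In the hydroxyl-directed vanadium/t-BuOOH epoxidation the peroxo-vanadium alkoxide of the homoallylic 3β-OH should deliver oxygen to the β face of the electron-rich Z C1–C10 alkene, stereospecifically giving the cis 1β,10β-oxirane, while the two conjugated alkenes are too electron-poor to react.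

Compound list
1 | 4-methylanisole | COc1ccc(C)cc1 | starting material
2 | 1-methoxy-4-methylcyclohexa-1,4-diene | COC1=CCC(C)=CC1 | intermediate
3 | methyl (Z)-6-hydroperoxy-6-methoxy-4-methylhex-3-enoate | COC(=O)C/C=C(C)\CC(OC)OO | intermediate
4 | methyl (Z)-4-methyl-6-oxohex-3-enoate | COC(=O)C/C=C(C)\CC=O | intermediate
5 | methyl (triphenylphosphoranylidene)acetate | COC(=O)C=P(c1ccccc1)(c1ccccc1)c1ccccc1 | starting material
6 | dimethyl (2E,5Z)-5-methylocta-2,5-dienedioate | COC(=O)C/C=C(C)\C/C=C/C(=O)OC | intermediate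
7 | (2E,5Z)-5-methylocta-2,5-diene-1,8-diol | OCC/C=C(C)\C/C=C/CO | intermediate
8 | (Z)-5-[(2R,3R)-3-(hydroxymethyl)oxiran-2-yl]-4-methylpent-3-en-1-ol | OCC/C=C(C)\C[C@H]1O[C@@H]1CO | intermediate
9 | vinylmagnesium bromide | C=C[Mg]Br | starting material
10 | (2S,3R,5Z)-2-ethenyl-5-methyloct-5-ene-1,3,8-triol | OCC/C=C(C)\C[C@@H](O)[C@@H](C=C)CO | intermediate
11 | (Z)-5-[(2S,4R,5S)-5-ethenyl-2-(4-methoxyphenyl)-1,3-dioxan-4-yl]-4-methylpent-3-en-1-ol | OCC/C=C(C)\C[C@H]1O[C@@H](c2ccc(OC)cc2)OC[C@@H]1C=C | intermediate
12 | C12-(9-borabicyclononan-9-yl) O3-(9-borabicyclononan-9-yl) adduct of 11 | C12CCCC(CCC1)B2OCC/C=C(C)\C[C@H]1O[C@@H](c2ccc(OC)cc2)OC[C@@H]1CCB1C2CCCC1CCC2 | intermediate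
13 | (Z)-5-[(2S,4R,5S)-5-(2-hydroxyethyl)-2-(4-methoxyphenyl)-1,3-dioxan-4-yl]-4-methylpent-3-en-1-ol | OCC/C=C(C)\C[C@H]1O[C@@H](c2ccc(OC)cc2)OC[C@@H]1CCO | intermediate
14 | bis-TBS ether of 13 | CC(C)(C)[Si](C)(C)OCC/C=C(C)\C[C@H]1O[C@@H](c2ccc(OC)cc2)OC[C@@H]1CCO[Si](C)(C)C(C)(C)C | intermediate
15 | (2S,3R,5Z)-8-(TBSO)-2-[2-(TBSO)ethyl]-3-(4-methoxybenzyloxy)-5-methyloct-5-en-1-ol | CC(C)(C)[Si](C)(C)OCC/C=C(C)\C[C@@H](OCc1ccc(OC)cc1)[C@@H](CCO[Si](C)(C)C(C)(C)C)CO | intermediate
16 | (2R,3R,5Z)-8-(TBSO)-2-[2-(TBSO)ethyl]-3-(4-methoxybenzyloxy)-5-methyloct-5-enal | CC(C)(C)[Si](C)(C)OCC/C=C(C)\C[C@@H](OCc1ccc(OC)cc1)[C@@H](CCO[Si](C)(C)C(C)(C)C)C=O | intermediate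
17 | hydroxyacetone | CC(=O)CO | starting material
18 | 1-(tert-butyldiphenylsilyloxy)propan-2-one | CC(=O)CO[Si](c1ccccc1)(c1ccccc1)C(C)(C)C | intermediate
19 | tert-butyldiphenyl{[2-(trimethylsilyloxy)prop-2-en-1-yl]oxy}silane | C=C(O[Si](C)(C)C)CO[Si](c1ccccc1)(c1ccccc1)C(C)(C)C | intermediate
20 | (4R,5S,6R,8Z)-11-(TBSO)-5-[2-(TBSO)ethyl]-1-(TBDPSO)-4-hydroxy-6-(4-methoxybenzyloxy)-8-methylundec-8-en-2-one | CC(C)(C)[Si](C)(C)OCC/C=C(C)\C[C@@H](OCc1ccc(OC)cc1)[C@@H](CCO[Si](C)(C)C(C)(C)C)[C@H](O)CC(=O)CO[Si](c1ccccc1)(c1ccccc1)C(C)(C)C | intermediate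
21 | (4R,5S,6R,8Z)-1-(TBDPSO)-4,11-dihydroxy-5-(2-hydroxyethyl)-6-(4-methoxybenzyloxy)-8-methylundec-8-en-2-one | OCC/C=C(C)\C[C@@H](OCc1ccc(OC)cc1)[C@@H](CCO)[C@H](O)CC(=O)CO[Si](c1ccccc1)(c1ccccc1)C(C)(C)C | intermediate
22 | C12 lactol of the C3 aldehyde (C12 epimers) | O=CC/C=C(C)\C[C@@H](OCc1ccc(OC)cc1)[C@H]1CC(O)O[C@@H]1CC(=O)CO[Si](c1ccccc1)(c1ccccc1)C(C)(C)C | intermediate
23 | (3Z,6R)-6-(4-methoxybenzyloxy)-4-methyl-6-{(2R,3R)-5-oxo-2-[3-(TBDPSO)-2-oxopropyl]oxolan-3-yl}hex-3-enal | O=CC/C=C(C)\C[C@@H](OCc1ccc(OC)cc1)[C@H]1CC(=O)O[C@@H]1CC(=O)CO[Si](c1ccccc1)(c1ccccc1)C(C)(C)C | intermediate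
24 | (1(10)Z)-3β,4α-dihydroxy-8β-(4-methoxybenzyloxy)-15-(TBDPSO)germacr-1(10)-en-12,6α-olide | C1C(=O)O[C@@H]2C[C@@](O)(CO[Si](c3ccccc3)(c3ccccc3)C(C)(C)C)[C@@H](O)C/C=C(C)\C[C@@H](OCc3ccc(OC)cc3)[C@@H]12 | intermediate
25 | 3,4-bis-TES ether of 24 | C1C(=O)O[C@@H]2C[C@@](O[Si](CC)(CC)CC)(CO[Si](c3ccccc3)(c3ccccc3)C(C)(C)C)[C@@H](O[Si](CC)(CC)CC)C/C=C(C)\C[C@@H](OCc3ccc(OC)cc3)[C@@H]12 | intermediate
26 | 11-(dimethylaminomethyl) derivative of 25 (C11 epimers) | CN(C)CC1C(=O)O[C@@H]2C[C@@](O[Si](CC)(CC)CC)(CO[Si](c3ccccc3)(c3ccccc3)C(C)(C)C)[C@@H](O[Si](CC)(CC)CC)C/C=C(C)\C[C@@H](OCc3ccc(OC)cc3)[C@@H]12 | intermediate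
27 | trimethylammonium iodide of 26 | C[N+](C)(C)CC1C(=O)O[C@@H]2C[C@@](O[Si](CC)(CC)CC)(CO[Si](c3ccccc3)(c3ccccc3)C(C)(C)C)[C@@H](O[Si](CC)(CC)CC)C/C=C(C)\C[C@@H](OCc3ccc(OC)cc3)[C@@H]12.[I-] | intermediate
28 | 11(13)-methylene lactone with 8β-OPMB | C=C1C(=O)O[C@@H]2C[C@@](O[Si](CC)(CC)CC)(CO[Si](c3ccccc3)(c3ccccc3)C(C)(C)C)[C@@H](O[Si](CC)(CC)CC)C/C=C(C)\C[C@@H](OCc3ccc(OC)cc3)[C@@H]12 | intermediate
29 | 11(13)-methylene lactone with free 8β-OH | C=C1C(=O)O[C@@H]2C[C@@](O[Si](CC)(CC)CC)(CO[Si](c3ccccc3)(c3ccccc3)C(C)(C)C)[C@@H](O[Si](CC)(CC)CC)C/C=C(C)\C[C@@H](O)[C@@H]12 | intermediate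
30 | angelic acid ((Z)-2-methylbut-2-enoic acid) | OC(=O)/C(C)=C\C | starting material
31 | silylated 8β-angelate | C=C1C(=O)O[C@@H]2C[C@@](O[Si](CC)(CC)CC)(CO[Si](c3ccccc3)(c3ccccc3)C(C)(C)C)[C@@H](O[Si](CC)(CC)CC)C/C=C(C)\C[C@@H](OC(=O)/C(C)=C\C)[C@@H]12 | intermediate
32 | (1(10)Z)-8β-angeloyloxy-3β,4α,15-trihydroxygermacra-1(10),11(13)-dien-12,6α-olide | C=C1C(=O)O[C@@H]2C[C@@](O)(CO)[C@@H](O)C/C=C(C)\C[C@@H](OC(=O)/C(C)=C\C)[C@@H]12 | intermediate
33 | CNP0307250.1 | C=C1C(=O)O[C@@H]2C[C@@](O)(CO)[C@@H](O)C[C@H]3O[C@@]3(C)C[C@@H](OC(=O)/C(C)=C\C)[C@@H]12 | target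

Total step count: 23. Longest linear sequence: 21 steps (steps 1–11 and 14–23); steps 12 and 13 form the two-step side branch.

Steps most likely to fail

**Step 17.**
- Risk: Dimerisation or plain reduction of the aldehyde may outrun the entropically costly ring closure. Reductive cleavage of the C15–O bond next to the ketone may compete, and control over the diol configuration may be weak.
- Fallback: It sets out from 23 and replaces the soluble one-electron donor by low-valent titanium. TiCl3(DME)1.5 and Zn–Cu couple are used in DME at 0 to 25 °C, with 23 added over many hours. Both carbonyl oxygens are anchored on the titanium surface before the C3–C4 bond forms (the pinacol stage of the McMurry reaction, a classical entry to macrocyclic 1,2-diols). Closure then does not depend on a free ketyl finding the ketone, and the samarium enolate pathway for C–O cleavage is absent. The low temperature keeps the reaction from running on to the alkene.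
- Return: The route is rejoined at 24, and no compound outside the list is made (F0).

**Step 23.**
- Risk: Oxygen may be delivered to the wrong alkene face if the ring conformation overrides the hydroxyl direction, and the free hydroxyls may open the fresh epoxide at the Lewis-acidic metal.
- Fallback: It sets out from 31 and builds the oxirane in two polar stages that invert the intrinsic face preference. NBS in aqueous THF at 0 °C should place bromonium on the exposed face and water on the tertiary C10 from the other side, giving the silylated 1α-bromo-10β-hydroxy compound F1. Ag2O in THF then closes the ring by backside displacement at C1 to the silylated 1β,10β-epoxide F2.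
- Return: Buffered fluoride (Et3N·3HF, MeCN) removes the three silyl groups and the route ends at 33.

**Step 14.**
- Risk: Activation of the aldehyde by the Lewis acid may let the C1–C10 alkene attack C6 (Prins-type six-membered closure) in competition with 19. Regioisomeric enol silane carried over from step 13 may also erode the result.
- Fallback: It sets out from 16 and 18 and uses no external Lewis acid. Ketone 18 is enolised on its methyl side with Ipc2BCl (the enantiomer matched to Felkin–Anh attack) and Et3N in Et2O at 0 °C. It is then added to 16 at −78 °C through a closed six-membered boron aldol transition state, followed by buffered H2O2 work-up. Reagent control supports the substrate bias at C6, and step 13 is skipped.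
- Return: The route is rejoined at 20, and no compound outside the list is made (F0).

Further compounds
F0 | step 17 | none | none
F1 | step 23 | 1α-bromo-10β-hydroxy derivative of 31 | C=C1C(=O)O[C@@H]2C[C@@](O[Si](CC)(CC)CC)(CO[Si](c3ccccc3)(c3ccccc3)C(C)(C)C)[C@@H](O[Si](CC)(CC)CC)C[C@H](Br)[C@](O)(C)C[C@@H](OC(=O)/C(C)=C\C)[C@@H]12
F2 | step 23 | 1β,10β-epoxide of 31 | C=C1C(=O)O[C@@H]2C[C@@](O[Si](CC)(CC)CC)(CO[Si](c3ccccc3)(c3ccccc3)C(C)(C)C)[C@@H](O[Si](CC)(CC)CC)C[C@H]3O[C@@]3(C)C[C@@H](OC(=O)/C(C)=C\C)[C@@H]12
F0 | step 14 | none | none
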